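**Strategy.** Everything rests on cutting the bond between the quaternary carbon C2 of the pyran ring and the first CH2 of the side chain. C2 bears O1 and is tied to C4 through the C3=C4 double bond, so it is the β-carbon of a latent vinylogous ester, a 2-methylchromone. A copper-catalysed asymmetric conjugate addition of the complete C16 homoallylic Grignard reagent to a 6-silyloxy-2-methylchromone joins both halves, sets the (S) quaternary centre under ligand control and, through triflation of the enolate in the same flask, stores the C3=C4 alkene of the target. Triflate reduction and desilylation then finish the synthesis.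

Key step: step 6

Remark on the chemistry: C2 of the target is (S). The sense of induction of the chiral ligand in step 6 is not predicted here; the antipode that delivers the alkyl group to the Si face of C2 (Si with respect to O1 > C3 > CH3) is to be identified in a small-scale run and then used.

**Step 1**
Reactants: 1 dihydro-β-ionone, 4-(2,6,6-trimethylcyclohex-1-en-1-yl)butan-2-one
Product: 3 terminal alkyne 2-(but-3-yn-1-yl)-1,3,3-trimethylcyclohex-1-ene, via enol phosphate 2 (not isolated)
Conditions: LDA (1.1 equiv), THF, −78 °C; ClP(O)(OEt)2, −78 °C to rt; LDA (2.3 equiv), −78 °C to rt; H2O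
Reagents that add atoms: none
Why: Kinetic deprotonation at the methyl group gives the terminal enol diethyl phosphate, which LDA eliminates to the lithium acetylide (Negishi methyl ketone to terminal alkyne protocol); no stereocenter is formed.

**Step 2**
Reactants: 3 terminal alkyne 2-(but-3-yn-1-yl)-1,3,3-trimethylcyclohex-1-ene
Product: 6 homoallylic alcohol (E)-4-methyl-6-(2,6,6-trimethylcyclohex-1-en-1-yl)hex-3-en-1-ol, via alkenyldimethylalane 4 (not isolated), via lithium alkenylalanate 5 (not isolated)
Conditions: Me3Al (2 equiv), Cp2ZrCl2 (0.25 equiv), CH2Cl2, 0 °C to rt; volatiles removed, hexane/THF, n-BuLi (1 equiv), −78 °C; oxirane, −78 to 0 °C; aq. Rochelle salt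
Reagents that add atoms: trimethylaluminium C[Al](C)C; oxirane C1CO1
Why: Zirconocene-catalysed Negishi carboalumination adds methyl and aluminium syn across the alkyne with aluminium at the terminus, which fixes the E trisubstituted alkene, and the derived alanate opens oxirane with retention of the alkene geometry.

**Step 3**
Reactants: 6 homoallylic alcohol (E)-4-methyl-6-(2,6,6-trimethylcyclohex-1-en-1-yl)hex-3-en-1-ol
Product: 7 homoallylic bromide 2-[(E)-6-bromo-3-methylhex-3-en-1-yl]-1,3,3-trimethylcyclohex-1-ene
Conditions: CBr4, PPh3, CH2Cl2, 0 °C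
Reagents that add atoms: carbon tetrabromide BrC(Br)(Br)Br
Why: Appel bromination converts the primary alcohol under neutral conditions that should leave both alkenes and the E geometry untouched.

**Step 4**
Reactants: 8 2',5'-dihydroxyacetophenone
Product: 10 6-hydroxy-2-methyl-4H-chromen-4-one, via 1,3-diketone 9 (not isolated)
Conditions: NaH (5 equiv), EtOAc, THF, reflux, under argon; then conc. HCl, AcOH, 100 °C
Reagents that add atoms: ethyl acetate CCOC(C)=O
Why: Claisen condensation of the acetophenone enolate with ethyl acetate gives the 1,3-diketone, and acid-catalysed cyclodehydration through the 2'-hydroxyl closes the pyranone ring (classical 2-methylchromone synthesis).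

**Step 5**
Reactants: 10 6-hydroxy-2-methyl-4H-chromen-4-one
Product: 11 2-methyl-6-[(triisopropylsilyl)oxy]-4H-chromen-4-one
Conditions: TIPSCl, imidazole, DMF, rt
Reagents that add atoms: chlorotriisopropylsilane CC(C)[Si](Cl)(C(C)C)C(C)C
Why: Standard silylation of the only hydroxyl gives an aryl silyl ether that should tolerate Grignard, palladium and formate conditions and be cleaved by fluoride at the end.

**Step 6**
Reactants: 7 homoallylic bromide 2-[(E)-6-bromo-3-methylhex-3-en-1-yl]-1,3,3-trimethylcyclohex-1-ene; 11 2-methyl-6-[(triisopropylsilyl)oxy]-4H-chromen-4-one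
Product: 14 enol triflate (S)-2-methyl-2-[(E)-4-methyl-6-(2,6,6-trimethylcyclohex-1-en-1-yl)hex-3-en-1-yl]-6-[(triisopropylsilyl)oxy]-2H-chromen-4-yl trifluoromethanesulfonate, via Grignard reagent 12 (not isolated), via bromomagnesium enolate 13 (not isolated)
Conditions: 7, Mg turnings, 2-MeTHF, 40 °C; added slowly to 11, CuBr·SMe2 (5 mol %), TADDOL-derived chiral phosphine–phosphite ligand (6 mol %), 2-MeTHF, −78 °C; then N-(5-chloropyridin-2-yl)triflimide (Comins reagent), THF, −78 to 0 °C; aq. NH4Cl
Reagents that add atoms: N-(5-chloropyridin-2-yl)-1,1,1-trifluoro-N-(trifluoromethylsulfonyl)methanesulfonamide (Comins reagent) FC(F)(F)S(=O)(=O)N(c1ccc(Cl)cn1)S(=O)(=O)C(F)(F)F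
Why: The Grignard reagent transmetalates to the ligated monovalent copper bromide, the alkylcopper species forms a π-complex with the C2=C3 bond of the chromone, oxidative addition at C2 gives a trivalent copper σ-alkyl enolate and reductive elimination forms the C2–CH2 bond, after which the bromomagnesium enolate is O-sulfonylated by the triflimide. The closest known reaction type is the copper-catalysed asymmetric 1,4-addition of alkyl Grignard reagents to 2-methylchromones giving 2,2-dialkylchroman-4-ones, combined with the standard triflation of conjugate-addition enolates. No ring is closed. The only new stereocenter, C2, is set by the chiral ligand on copper, which shields one face of the flat pyranone so that the alkyl group arrives on the Si face and C2 becomes (S). The step needs 1,4- over 1,2-addition and over deprotonation of the vinylogous 2-methyl group, which the soft copper nucleophile, the low temperature and the slow addition should secure, and O- over C-sulfonylation, which the hard triflimide electrophile secures. The aryl silyl ether and both chain alkenes are inert, and the enolate is kept at or below 0 °C so that retro-oxa-Michael opening of the pyran ring should not erode the configuration at C2.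

**Step 7**
Reactants: 14 enol triflate (S)-2-methyl-2-[(E)-4-methyl-6-(2,6,6-trimethylcyclohex-1-en-1-yl)hex-3-en-1-yl]-6-[(triisopropylsilyl)oxy]-2H-chromen-4-yl trifluoromethanesulfonate
Product: 15 silyl-protected chromene (S)-triisopropyl({2-methyl-2-[(E)-4-methyl-6-(2,6,6-trimethylcyclohex-1-en-1-yl)hex-3-en-1-yl]-2H-chromen-6-yl}oxy)silane
Conditions: Pd(OAc)2 (5 mol %), PPh3 (10 mol %), HCO2H, Bu3N, DMF, 60 °C, dark
Reagents that add atoms: none
Why: Palladium-catalysed formate reduction of the enol triflate (oxidative addition to zerovalent palladium, formate-to-hydride exchange with loss of CO2, reductive elimination) replaces the triflate by hydrogen and leaves the C3=C4 alkene, the chain alkenes and C2 untouched.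

**Step 8**
Reactants: 15 silyl-protected chromene (S)-triisopropyl({2-methyl-2-[(E)-4-methyl-6-(2,6,6-trimethylcyclohex-1-en-1-yl)hex-3-en-1-yl]-2H-chromen-6-yl}oxy)silane
Product: 16 target (S)-2-methyl-2-[(E)-4-methyl-6-(2,6,6-trimethylcyclohex-1-en-1-yl)hex-3-en-1-yl]-2H-chromen-6-ol
Conditions: TBAF, AcOH, THF, 0 °C, under argon, dark
Reagents that add atoms: none
Why: Fluoride cleaves the aryl silyl ether, and the acetic acid buffer and exclusion of air and light should protect the electron-rich chromenol from oxidation and from photochemical ring opening that would scramble C2.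

**Compound list**
1 | dihydro-β-ionone, 4-(2,6,6-trimethylcyclohex-1-en-1-yl)butan-2-one | CC1=C(CCC(C)=O)C(C)(C)CCC1 | starting material
2 | diethyl 4-(2,6,6-trimethylcyclohex-1-en-1-yl)but-1-en-2-yl phosphate (formed in the flask) | CC1=C(CCC(=C)OP(=O)(OCC)OCC)C(C)(C)CCC1 | intermediate
3 | 2-(but-3-yn-1-yl)-1,3,3-trimethylcyclohex-1-ene | CC1=C(CCC#C)C(C)(C)CCC1 | intermediate
4 | dimethyl[(E)-2-methyl-4-(2,6,6-trimethylcyclohex-1-en-1-yl)but-1-en-1-yl]alane (formed in the flask) | CC1=C(CC/C(C)=C/[Al](C)C)C(C)(C)CCC1 | intermediate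
5 | lithium butyl(dimethyl)[(E)-2-methyl-4-(2,6,6-trimethylcyclohex-1-en-1-yl)but-1-en-1-yl]alanate (formed in the flask) | [Li+].CC1=C(CC/C(C)=C/[Al-](C)(C)CCCC)C(C)(C)CCC1 | intermediate
6 | (E)-4-methyl-6-(2,6,6-trimethylcyclohex-1-en-1-yl)hex-3-en-1-ol | CC1=C(CC/C(C)=C/CCO)C(C)(C)CCC1 | intermediate
7 | 2-[(E)-6-bromo-3-methylhex-3-en-1-yl]-1,3,3-trimethylcyclohex-1-ene | CC1=C(CC/C(C)=C/CCBr)C(C)(C)CCC1 | intermediate
8 | 2',5'-dihydroxyacetophenone | CC(=O)c1cc(O)ccc1O | starting material
9 | 1-(2,5-dihydroxyphenyl)butane-1,3-dione (formed in the flask) | CC(=O)CC(=O)c1cc(O)ccc1O | intermediate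
10 | 6-hydroxy-2-methyl-4H-chromen-4-one | Cc1cc(=O)c2cc(O)ccc2o1 | intermediate
11 | 2-methyl-6-[(triisopropylsilyl)oxy]-4H-chromen-4-one | Cc1cc(=O)c2cc(O[Si](C(C)C)(C(C)C)C(C)C)ccc2o1 | intermediate
12 | [(E)-4-methyl-6-(2,6,6-trimethylcyclohex-1-en-1-yl)hex-3-en-1-yl]magnesium bromide (formed in the flask) | CC1=C(CC/C(C)=C/CC[Mg]Br)C(C)(C)CCC1 | intermediate
13 | bromomagnesium (S)-2-methyl-2-[(E)-4-methyl-6-(2,6,6-trimethylcyclohex-1-en-1-yl)hex-3-en-1-yl]-6-[(triisopropylsilyl)oxy]-2H-chromen-4-olate (formed in the flask) | CC1=C(CC/C(C)=C/CC[C@@]2(C)C=C(O[Mg]Br)c3cc(O[Si](C(C)C)(C(C)C)C(C)C)ccc3O2)C(C)(C)CCC1 | intermediate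
14 | (S)-2-methyl-2-[(E)-4-methyl-6-(2,6,6-trimethylcyclohex-1-en-1-yl)hex-3-en-1-yl]-6-[(triisopropylsilyl)oxy]-2H-chromen-4-yl trifluoromethanesulfonate | CC1=C(CC/C(C)=C/CC[C@@]2(C)C=C(OS(=O)(=O)C(F)(F)F)c3cc(O[Si](C(C)C)(C(C)C)C(C)C)ccc3O2)C(C)(C)CCC1 | intermediate
15 | (S)-triisopropyl({2-methyl-2-[(E)-4-methyl-6-(2,6,6-trimethylcyclohex-1-en-1-yl)hex-3-en-1-yl]-2H-chromen-6-yl}oxy)silane | CC1=C(CC/C(C)=C/CC[C@@]2(C)C=Cc3cc(O[Si](C(C)C)(C(C)C)C(C)C)ccc3O2)C(C)(C)CCC1 | intermediate
16 | (S)-2-methyl-2-[(E)-4-methyl-6-(2,6,6-trimethylcyclohex-1-en-1-yl)hex-3-en-1-yl]-2H-chromen-6-ol | CC1=C(CC/C(C)=C/CC[C@@]2(C)C=Cc3cc(O)ccc3O2)C(C)(C)CCC1 | target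

**Step count.** Total: 8 steps. Longest linear sequence: 6 steps (steps 1, 2, 3, 6, 7, 8).

**Steps most likely to fail**

1. Step 6. Facial discrimination at the hindered β,β-disubstituted acceptor may be insufficient, and enolisation of the 2-methyl group or incomplete O-sulfonylation of the crowded magnesium enolate may compete.
   Fallback (racemic series and resolution), setting out from 7 and 11: the Grignard reagent 12 is added with CuBr·SMe2 (10 mol %) and no chiral ligand in THF at −78 °C, and the enolate is protonated with aqueous NH4Cl. This gives racemic 2-methyl-2-[(E)-4-methyl-6-(2,6,6-trimethylcyclohex-1-en-1-yl)hex-3-en-1-yl]-6-[(triisopropylsilyl)oxy]chroman-4-one F1. Preparative chromatography on a chiral stationary phase gives the (S)-chromanone F2. KHMDS in THF at −78 °C converts it into the potassium enolate F3, which is sulfonylated in the same flask with the triflimide of step 6. The fallback comes back to the route at 14.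

2. Step 2. Transfer of the alkenyl group from the alanate to oxirane may be incomplete, or protodealumination may give the methyl-capped diene.
   Fallback, setting out from 1: cyclopropylmagnesium bromide in THF at 0 °C adds to the ketone to give the cyclopropyl carbinol 2-cyclopropyl-4-(2,6,6-trimethylcyclohex-1-en-1-yl)butan-2-ol F4. Julia–Johnson ring opening of the cyclopropylcarbinol (48 % aqueous HBr, 0 °C, short contact, or MgBr2·OEt2 in Et2O) gives the homoallylic bromide as an E-rich mixture. The E isomer is taken by chromatography on AgNO3-impregnated silica. The fallback comes back to the route at 7 and bypasses steps 1 to 3.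

3. Step 4. The hydroquinone polyanion may be oxidised by traces of air, and C-acylation of the poorly soluble trisodium salt may be incomplete.
   Fallback, setting out from 8: Kostanecki–Robinson acylation (Ac2O, NaOAc, 170 °C) gives 3-acetyl-2-methyl-4-oxo-4H-chromen-6-yl acetate F5. Boiling aqueous Na2CO3 removes the phenolic acetate and, by retro-Claisen cleavage, the 3-acetyl group. Acidification brings the fallback back to the route at 10.

**Further compounds**
F1 | step 6 | racemic 2-methyl-2-[(E)-4-methyl-6-(2,6,6-trimethylcyclohex-1-en-1-yl)hex-3-en-1-yl]-6-[(triisopropylsilyl)oxy]chroman-4-one | CC1=C(CC/C(C)=C/CCC2(C)CC(=O)c3cc(O[Si](C(C)C)(C(C)C)C(C)C)ccc3O2)C(C)(C)CCC1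
F2 | step 6 | (S)-2-methyl-2-[(E)-4-methyl-6-(2,6,6-trimethylcyclohex-1-en-1-yl)hex-3-en-1-yl]-6-[(triisopropylsilyl)oxy]chroman-4-one | CC1=C(CC/C(C)=C/CC[C@@]2(C)CC(=O)c3cc(O[Si](C(C)C)(C(C)C)C(C)C)ccc3O2)C(C)(C)CCC1
F3 | step 6 | potassium (S)-2-methyl-2-[(E)-4-methyl-6-(2,6,6-trimethylcyclohex-1-en-1-yl)hex-3-en-1-yl]-6-[(triisopropylsilyl)oxy]-2H-chromen-4-olate | CC1=C(CC/C(C)=C/CC[C@@]2(C)C=C([O-])c3cc(O[Si](C(C)C)(C(C)C)C(C)C)ccc3O2)C(C)(C)CCC1.[K+]
F4 | step 2 | 2-cyclopropyl-4-(2,6,6-trimethylcyclohex-1-en-1-yl)butan-2-ol (racemic) | CC1=C(CCC(C)(O)C2CC2)C(C)(C)CCC1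
F5 | step 4 | 3-acetyl-2-methyl-4-oxo-4H-chromen-6-yl acetate | CC(=O)Oc1ccc2oc(C)c(C(C)=O)c(=O)c2c1
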